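All runs were generated by integration for substances that don't exist; scatter was added.

**The vessel.** Our vessel is closed, stirred and isothermal. In it, substrate and reagent turn reversibly into target and into isomer of the product.

| flask | substrate | reagent | remark | time |
|---|---|---|---|---|
| autumn | 0.10 M | 0.10 M | run made earlier |  |
| summer | 0.10 M | 0.40 M | run made earlier |  |
| flask | 0.10 M | 0.200 M |  | 12 d |

| run | time / d | isomer of the product / % | target / % | substrate / % |
|---|---|---|---|---|
| autumn | 0.625 | 19.4 | 41.2 | 38.7 |
| autumn | 1.04 | 19.4 | 41.3 | 39.0 |
| autumn | 1.67 | 19.7 | 41.2 | 39.4 |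
| autumn | 2.50 | 19.7 | 40.5 | 38.4 |
| autumn | 4.00 | 20.0 | 40.7 | 38.4 |
| autumn | 8.00 | 19.4 | 41.2 | 39.1 |
| summer | 1.25 | 29.3 | 63.1 | 7.7 |
| summer | 2.50 | 30.2 | 62.5 | 7.5 |
| summer | 4.00 | 30.2 | 61.5 | 8.0 |
| summer | 5.00 | 30.1 | 62.2 | 7.8 |
| summer | 6.00 | 30.0 | 62.7 | 8.0 |
| summer | 8.00 | 30.1 | 61.3 | 7.2 |

(readings scatter by 0.5 percentage points)

- reactions considered so far: substrate + reagent <-> isomer of the product; substrate + reagent <-> target

- ratio of isomer of the product to target at 3.0 min
- ratio of isomer of the product to target at 12 d

**Plateau mean.** The readings of both runs lie nearly level, so our rule of thumb replaces each curve by its mean. In the autumn run the mean fractions of the charge are 0.196 isomer and 0.410 target. The autumn isomer reading at 4.00 d stands 0.4 percentage points above its mean, less than the scatter of 0.5 points.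

So the autumn run gives 0.478 for the plateau ratio, mean isomer fraction over mean target fraction. The summer run gives 0.482, with 4.00 times the reagent. Each product takes up one substrate and one reagent, so both drop out of the ratio at equilibrium. The flask has 2.00 equivalents of reagent, between the 1.00 and 4.00 of the runs, so we commit to 0.478 at 12 d.

**The border.** The first autumn reading, earlier than the first summer one, comes 300 times later than 3.0 min. So no reading of either run stands at that moment to enter a mean. An early ratio follows the forward rates (kinetic control), a plateau ratio the equilibrium (thermodynamic control), so we leave 3.0 min open.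

**The forecast.** It gives 0.48 at 12 d and 0.48 at 3.0 min, warning: “If the products form under kinetic control, the early ratio could differ greatly in either direction.”

**The flask.** The flask gives 0.481 at 3.0 min and 0.481 at 12 d.

    substrate + reagent ⇌ isomer of the product (K = 13.0 L mol⁻¹, k = 0.00138 L mol⁻¹ s⁻¹)
    substrate + reagent ⇌ target (K = 27.0 L mol⁻¹, k = 0.00287 L mol⁻¹ s⁻¹)

The rate constants of the isomer and target steps stand in the ratio 0.481, and their equilibrium constants in the ratio 0.481. At 12 d the flask holds 55.7 % target, and the plateau ratio turns that into 26.6 % isomer, against 26.8 % in the flask. A neighbour flask charged with 0.40 M substrate, its reagent as in the flask, holds 30.3 % target at 12.0 d, in percent of its substrate charged. There the plateau ratio gives 14.5 % isomer, against 14.6 % in that flask.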